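**Retrosynthetic overview**
1. The 2,3-dihydrofuran is made last by dehydrating the C1 hemiketal (1-hydroxy-1,4-epoxide); the O8 methacrylate goes on just before.
2. The ten-membered ring and the 5E-ylidene butenolide come from an intramolecular vinylogous aldol condensation (C5–C6) of a butenolide onto a C5 aldehyde.
3. The butenolide comes from a 3,4-disubstituted furan (singlet oxygen, then NaBH4); the C5 aldehyde comes from the vinyl group of linalool.
4. Key fragment union: intermolecular copper-catalysed Mukaiyama aldol (C9–C10, sets C10) between a furyl methyl ketone enol silane and a 1,2-diketone from (R)-linalool (C4); C8 is set by transfer hydrogenation.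
5. Ring order: furan (bought) → oxolane hemiketal → butenolide → ten-membered carbocycle → dihydrofuran.

Assumption: germacrane numbering is used (ring C1–C10, lactone carbons C11–C13, C14 on C10, C15 on C4); centres that are epimer mixtures (anomeric or transient carbinol centres) are drawn without a descriptor.

**Route**

Step 1
Reactants: 1 (R)-(−)-linalool
Product: 2 triethyl{[(3R)-3,7-dimethylocta-1,6-dien-3-yl]oxy}silane
Conditions: Et3SiOTf, 2,6-lutidine, CH2Cl2, −78 → 0 °C
Reagents that add atoms: triethylsilyl trifluoromethanesulfonate, CC[Si](CC)(CC)OS(=O)(=O)C(F)(F)F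
Why: Silyl triflate silylation of the hindered tertiary allylic alcohol masks O4 so that the later 1,2-diketone stays open-chain; the C4 stereocentre (R) is taken unchanged from the chiral pool.

Step 2
Reactants: 2 triethyl{[(3R)-3,7-dimethylocta-1,6-dien-3-yl]oxy}silane
Product: 4 (4R)-4-methyl-4-(triethylsilyloxy)hex-5-enal, via ozonide 3 (not isolated)
Conditions: O3 (1.0 equiv, Sudan Red 7B end point), CH2Cl2, −78 °C; then PPh3, −78 °C → rt
Reagents that add atoms: ozone, [O-][O+]=O
Why: Chemoselective ozonolysis, in which the electron-rich trisubstituted alkene is cleaved much faster than the monosubstituted vinyl group and phosphine reduction of the ozonide releases the aldehyde.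

Step 3
Reactants: 4 (4R)-4-methyl-4-(triethylsilyloxy)hex-5-enal
Product: 6 (6R)-3-hydroxy-6-methyl-6-(triethylsilyloxy)oct-7-en-2-one (both C3 epimers), via ethoxyvinyl carbinol 5 (not isolated)
Conditions: ethyl vinyl ether, t-BuLi, THF, −78 → 0 °C; then 4, −78 °C; then 0.5 M HCl, THF, 0 °C
Reagents that add atoms: ethyl vinyl ether, C=COCC; water, O
Why: 1,2-Addition of the acyl-anion equivalent 1-ethoxyvinyllithium followed by mild enol-ether hydrolysis gives the acyloin, whose new carbinol centre needs no control because it is oxidised in the next step.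

Step 4
Reactants: 6 (6R)-3-hydroxy-6-methyl-6-(triethylsilyloxy)oct-7-en-2-one
Product: 7 (6R)-6-methyl-6-(triethylsilyloxy)oct-7-ene-2,3-dione
Conditions: Dess–Martin periodinane, NaHCO3, CH2Cl2, 0 °C → rt
Reagents that add atoms: none
Why: Dess–Martin oxidation converts the acyloin into the 1,2-diketone under buffered conditions that leave the silyl ether and the vinyl group alone.

Step 5
Reactants: 8 diethyl furan-3,4-dicarboxylate
Product: 9 furan-3,4-diyldimethanol
Conditions: LiAlH4, THF, 0 °C → rt; aqueous work-up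
Reagents that add atoms: none
Why: Hydride reduction of both ester groups gives the symmetric diol.

Step 6
Reactants: 9 furan-3,4-diyldimethanol
Product: 10 [4-(hydroxymethyl)furan-3-yl]methyl acetate
Conditions: Ac2O (1.0 equiv), Et3N, DMAP (2 mol %), CH2Cl2, −20 °C; diol and diacetate recycled
Reagents that add atoms: acetic anhydride, CC(=O)OC(C)=O
Why: Statistical monoacylation of the symmetric diol (no stereocentre involved) installs the C13 acetate that stays to the end.

Step 7
Reactants: 10 [4-(hydroxymethyl)furan-3-yl]methyl acetate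
Product: 11 (4-formylfuran-3-yl)methyl acetate
Conditions: activated MnO2, CH2Cl2, rt
Reagents that add atoms: none
Why: MnO2 oxidises the furylic (benzylic-type) primary alcohol to the aldehyde without over-oxidation or ester cleavage.

Step 8
Reactants: 11 (4-formylfuran-3-yl)methyl acetate
Product: 12 [4-(1-hydroxyethyl)furan-3-yl]methyl acetate (racemic)
Conditions: MeMgBr (1.05 equiv), THF, −78 °C; aq. NH4Cl
Reagents that add atoms: methylmagnesium bromide, C[Mg]Br
Why: Grignard 1,2-addition to the aldehyde at −78 °C is far faster than attack on the acetate.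

Step 9
Reactants: 12 [4-(1-hydroxyethyl)furan-3-yl]methyl acetate
Product: 13 (4-acetylfuran-3-yl)methyl acetate
Conditions: activated MnO2, CH2Cl2, rt
Reagents that add atoms: none
Why: MnO2 oxidation of the secondary furylic alcohol gives the methyl ketone.

Step 10
Reactants: 13 (4-acetylfuran-3-yl)methyl acetate
Product: 14 {4-[1-(trimethylsilyloxy)ethenyl]furan-3-yl}methyl acetate
Conditions: Me3SiOTf, Et3N, CH2Cl2, 0 °C
Reagents that add atoms: trimethylsilyl trifluoromethanesulfonate, C[Si](C)(C)OS(=O)(=O)C(F)(F)F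
Why: Soft enolisation (silyl triflate and amine) gives the enol silane of the methyl ketone, the only readily enolised site under these conditions.

Step 11
Reactants: 14 {4-[1-(trimethylsilyloxy)ethenyl]furan-3-yl}methyl acetate; 7 (6R)-6-methyl-6-(triethylsilyloxy)oct-7-ene-2,3-dione
Product: 17 {4-[(3S)-3-hydroxy-3-[(5R)-2-hydroxy-5-methyl-5-vinyloxolan-2-yl]butanoyl]furan-3-yl}methyl acetate (hemiketal; both anomers), via bis-silyl aldol 15 (not isolated), via open-chain diol 16 (not isolated)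
Conditions: Cu(OTf)2 (10 mol %, divalent copper), 2,2'-(propane-2,2-diyl)bis[(4S)-4-tert-butyl-4,5-dihydrooxazole] (11 mol %), THF, −78 °C; then HF·pyridine, pyridine, THF, 0 °C → rt
Reagents that add atoms: none
Why: Catalytic enantioselective Mukaiyama aldol addition in which the chelated 1,2-diketone is attacked by the enol silane at the less hindered methyl-ketone carbonyl on its si face, forming C9–C10 and setting C10 (S), after which fluoride removes both silyl groups so that O4 closes onto C1 as the hemiketal.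

Step 12
Reactants: 17 {4-[(3S)-3-hydroxy-3-[(5R)-2-hydroxy-5-methyl-5-vinyloxolan-2-yl]butanoyl]furan-3-yl}methyl acetate
Product: 18 {4-[(1R,3S)-1,3-dihydroxy-3-[(5R)-2-hydroxy-5-methyl-5-vinyloxolan-2-yl]butyl]furan-3-yl}methyl acetate
Conditions: RuCl[(R,R)-TsDPEN](p-cymene) (2 mol %), HCO2H/Et3N (5:2), CH2Cl2, 25 °C
Reagents that add atoms: none
Why: Noyori asymmetric transfer hydrogenation reduces only the heteroaryl ketone (the C1 carbonyl is locked as the hemiketal) and the (R,R)-catalyst sets C8 (R) by aryl/alkyl differentiation.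

Step 13
Reactants: 18 {4-[(1R,3S)-1,3-dihydroxy-3-[(5R)-2-hydroxy-5-methyl-5-vinyloxolan-2-yl]butyl]furan-3-yl}methyl acetate
Product: 19 {4-[(1R,3S)-3-hydroxy-3-[(5R)-2-hydroxy-5-methyl-5-vinyloxolan-2-yl]-1-(triethylsilyloxy)butyl]furan-3-yl}methyl acetate
Conditions: Et3SiCl (1.1 equiv), imidazole, DMF, 0 °C
Reagents that add atoms: chlorotriethylsilane, CC[Si](Cl)(CC)CC
Why: Silylation with the silyl chloride is selective for the secondary C8 hydroxyl over the tertiary hydroxyl and the tertiary hemiketal hydroxyl.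

Step 14
Reactants: 19 {4-[(1R,3S)-3-hydroxy-3-[(5R)-2-hydroxy-5-methyl-5-vinyloxolan-2-yl]-1-(triethylsilyloxy)butyl]furan-3-yl}methyl acetate
Product: 21 {4-[(1R,3S)-3-hydroxy-3-[(5R)-2-hydroxy-5-methyl-5-vinyloxolan-2-yl]-1-(triethylsilyloxy)butyl]-5-hydroxy-2-oxo-2,5-dihydrofuran-3-yl}methyl acetate (γ-hydroxybutenolide; both lactol epimers), via furan endoperoxide 20 (not isolated)
Conditions: O2, visible light, tetraphenylporphyrin (cat.), iPr2NEt, CH2Cl2, −78 °C → rt
Reagents that add atoms: dioxygen, O=O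
Why: [4+2] Cycloaddition of singlet oxygen to the furan followed by Kornblum–DeLaMare fragmentation, in which the hindered amine removes the less shielded bridgehead proton (C12–H next to CH2OAc, not C6–H next to the bulky silyloxyalkyl arm) and so places the lactone carbonyl at C12.

Step 15
Reactants: 21 γ-hydroxybutenolide
Product: 23 {4-[(1R,3S)-3-hydroxy-3-[(5R)-2-hydroxy-5-methyl-5-vinyloxolan-2-yl]-1-(triethylsilyloxy)butyl]-2-oxo-2,5-dihydrofuran-3-yl}methyl acetate (butenolide), via hydroxy acid 22 (not isolated)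
Conditions: NaBH4, EtOH/THF, −40 → 0 °C; then aq. citric acid to pH 3, rt
Reagents that add atoms: none
Why: Borohydride reduces the ring-opened aldehyde form of the pseudo-acid at low temperature while the closed hemiketal is untouched, and acidification lactonises the 4-hydroxy-enoic acid through O6, the only hydroxyl cis to the carboxyl.

Step 16
Reactants: 23 butenolide
Product: 25 {4-[(1R,3S)-3-[(5R)-5-formyl-2-hydroxy-5-methyloxolan-2-yl]-3-hydroxy-1-(triethylsilyloxy)butyl]-2-oxo-2,5-dihydrofuran-3-yl}methyl acetate, via ozonide 24 (not isolated)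
Conditions: O3 (Sudan Red 7B end point), CH2Cl2, −78 °C; then PPh3, −78 °C → rt
Reagents that add atoms: ozone, [O-][O+]=O
Why: Ozonolysis of the monosubstituted vinyl group, which reacts faster than the tetrasubstituted electron-poor butenolide alkene, unveils the non-enolisable C5 aldehyde.

Step 17
Reactants: 25 butenolide aldehyde
Product: 26 (1S,4R,8R,10S)-13-acetoxy-1,4-epoxy-1,5,10-trihydroxy-8-(triethylsilyloxy)germacr-7(11)-en-12,6-olide (C5 and C6 epimers)
Conditions: LiN(SiMe3)2 (3.2 equiv), THF (2 mM, slow addition of 25), −78 °C; AcOH, −78 °C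
Reagents that add atoms: none
Why: Intramolecular vinylogous aldol addition in which the lithium dienolate (2-lithiooxyfuran) of the butenolide attacks through C6 the non-enolisable α-alkoxy aldehyde held cis to the other arm on the oxolane ring, closing the ten-membered carbocycle and creating only transient centres at C5 and C6.

Step 18
Reactants: 26 macrocyclic aldol
Product: 28 (1S,4R,5E,8R,10S)-13-acetoxy-1,4-epoxy-1,10-dihydroxy-8-(triethylsilyloxy)germacra-5,7(11)-dien-12,6-olide, via C5 acetate 27 (not isolated)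
Conditions: Ac2O, pyridine, DMAP (cat.), CH2Cl2, 0 °C → rt; then DBU, rt
Reagents that add atoms: none
Why: Selective acetylation of the secondary C5 hydroxyl and E1cB elimination through the dienolate give the γ-ylidene butenolide, whose geometry (C4 cis to C7, that is 5E) is the only one the bridged ring can hold.

Step 19
Reactants: 28 ylidene butenolide silyl ether
Product: 29 (1S,4R,5E,8R,10S)-13-acetoxy-1,4-epoxy-1,8,10-trihydroxygermacra-5,7(11)-dien-12,6-olide
Conditions: Bu4NF, AcOH (1:1), THF, 0 °C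
Reagents that add atoms: none
Why: Buffered fluoride cleaves the secondary silyl ether without harming the esters or the enol lactone.

Step 20
Reactants: 29 triol
Product: 30 (1S,4R,5E,8R,10S)-13-acetoxy-1,4-epoxy-1,10-dihydroxy-8-(2-methylprop-2-enoyloxy)germacra-5,7(11)-dien-12,6-olide
Conditions: methacrylic anhydride, Et3N, DMAP (cat.), CH2Cl2, 0 °C
Reagents that add atoms: methacrylic anhydride, CC(=C)C(=O)OC(=O)C(C)=C
Why: DMAP-catalysed acylation is selective for the secondary C8 hydroxyl over the two tertiary hydroxyls.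

Step 21
Reactants: 30 hemiketal methacrylate
Product: 31 (4R,5E,8R,10S)-13-acetoxy-1,4-epoxy-10-hydroxy-8-(2-methylprop-2-enoyloxy)germacra-1,5,7(11)-trien-12,6-olide (CNP0394509.1)
Conditions: PPTS (10 mol %), 4 Å molecular sieves, benzene, 50 °C
Reagents that add atoms: none
Why: Acid-catalysed dehydration of the hemiketal through the C1 oxocarbenium ion (E1), which can lose a proton only from C2 because C10 is quaternary, forms the 2,3-dihydrofuran and completes the target.

**Compound list**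

1 | (R)-(−)-linalool, (3R)-3,7-dimethylocta-1,6-dien-3-ol | C=C[C@](C)(O)CCC=C(C)C | starting material
2 | triethyl{[(3R)-3,7-dimethylocta-1,6-dien-3-yl]oxy}silane | C=C[C@](C)(O[Si](CC)(CC)CC)CCC=C(C)C | intermediate
3 | ozonide of 2 at the trisubstituted alkene, 3,3-dimethyl-5-[(3R)-3-methyl-3-(triethylsilyloxy)pent-4-enyl]-1,2,4-trioxolane | C=C[C@](C)(O[Si](CC)(CC)CC)CCC1OOC(C)(C)O1 | intermediate
4 | (4R)-4-methyl-4-(triethylsilyloxy)hex-5-enal | C=C[C@](C)(O[Si](CC)(CC)CC)CCC=O | intermediate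
5 | (6R)-2-ethoxy-6-methyl-6-(triethylsilyloxy)octa-1,7-dien-3-ol (both C3 epimers) | C=C[C@](C)(O[Si](CC)(CC)CC)CCC(O)C(=C)OCC | intermediate
6 | (6R)-3-hydroxy-6-methyl-6-(triethylsilyloxy)oct-7-en-2-one (both C3 epimers) | C=C[C@](C)(O[Si](CC)(CC)CC)CCC(O)C(C)=O | intermediate
7 | (6R)-6-methyl-6-(triethylsilyloxy)oct-7-ene-2,3-dione | C=C[C@](C)(O[Si](CC)(CC)CC)CCC(=O)C(C)=O | intermediate
8 | diethyl furan-3,4-dicarboxylate | CCOC(=O)c1cocc1C(=O)OCC | starting material
9 | furan-3,4-diyldimethanol | OCc1cocc1CO | intermediate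
10 | [4-(hydroxymethyl)furan-3-yl]methyl acetate | CC(=O)OCc1cocc1CO | intermediate
11 | (4-formylfuran-3-yl)methyl acetate | CC(=O)OCc1cocc1C=O | intermediate
12 | [4-(1-hydroxyethyl)furan-3-yl]methyl acetate (racemic) | CC(=O)OCc1cocc1C(C)O | intermediate
13 | (4-acetylfuran-3-yl)methyl acetate | CC(=O)OCc1cocc1C(C)=O | intermediate
14 | {4-[1-(trimethylsilyloxy)ethenyl]furan-3-yl}methyl acetate | CC(=O)OCc1cocc1C(=C)O[Si](C)(C)C | intermediate
15 | {4-[(3S,7R)-3,7-dimethyl-4-oxo-7-(triethylsilyloxy)-3-(trimethylsilyloxy)non-8-enoyl]furan-3-yl}methyl acetate (bis-silyl aldol) | CC(=O)OCc1cocc1C(=O)C[C@](C)(O[Si](C)(C)C)C(=O)CC[C@@](C)(O[Si](CC)(CC)CC)C=C | intermediate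
16 | {4-[(3S,7R)-3,7-dihydroxy-3,7-dimethyl-4-oxonon-8-enoyl]furan-3-yl}methyl acetate (open-chain diol) | CC(=O)OCc1cocc1C(=O)C[C@](C)(O)C(=O)CC[C@@](C)(O)C=C | intermediate
17 | {4-[(3S)-3-hydroxy-3-[(5R)-2-hydroxy-5-methyl-5-vinyloxolan-2-yl]butanoyl]furan-3-yl}methyl acetate (hemiketal, both anomers) | CC(=O)OCc1cocc1C(=O)C[C@](C)(O)C1(O)CC[C@](C)(C=C)O1 | intermediate
18 | {4-[(1R,3S)-1,3-dihydroxy-3-[(5R)-2-hydroxy-5-methyl-5-vinyloxolan-2-yl]butyl]furan-3-yl}methyl acetate | CC(=O)OCc1cocc1[C@H](O)C[C@](C)(O)C1(O)CC[C@](C)(C=C)O1 | intermediate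
19 | {4-[(1R,3S)-3-hydroxy-3-[(5R)-2-hydroxy-5-methyl-5-vinyloxolan-2-yl]-1-(triethylsilyloxy)butyl]furan-3-yl}methyl acetate | CC(=O)OCc1cocc1[C@H](O[Si](CC)(CC)CC)C[C@](C)(O)C1(O)CC[C@](C)(C=C)O1 | intermediate
20 | furan endoperoxide of 19 (2,3,7-trioxabicyclo[2.2.1]hept-5-ene with CH2OAc on C6 and the silyloxybutyl chain on C5) | CC(=O)OCC1=C([C@H](O[Si](CC)(CC)CC)C[C@](C)(O)C3(O)CC[C@](C)(C=C)O3)C2OOC1O2 | intermediate
21 | {4-[(1R,3S)-3-hydroxy-3-[(5R)-2-hydroxy-5-methyl-5-vinyloxolan-2-yl]-1-(triethylsilyloxy)butyl]-5-hydroxy-2-oxo-2,5-dihydrofuran-3-yl}methyl acetate (γ-hydroxybutenolide, both lactol epimers) | CC(=O)OCC1=C([C@H](O[Si](CC)(CC)CC)C[C@](C)(O)C2(O)CC[C@](C)(C=C)O2)C(O)OC1=O | intermediate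
22 | ring-opened hydroxy acid of 21 after reduction, (2E,4R,6S)-2-(acetoxymethyl)-6-hydroxy-3-(hydroxymethyl)-6-[(5R)-2-hydroxy-5-methyl-5-vinyloxolan-2-yl]-4-(triethylsilyloxy)hept-2-enoic acid (carboxyl cis to CH2OH) | OC(=O)/C(COC(C)=O)=C(\CO)[C@H](O[Si](CC)(CC)CC)C[C@](C)(O)C1(O)CC[C@](C)(C=C)O1 | intermediate
23 | {4-[(1R,3S)-3-hydroxy-3-[(5R)-2-hydroxy-5-methyl-5-vinyloxolan-2-yl]-1-(triethylsilyloxy)butyl]-2-oxo-2,5-dihydrofuran-3-yl}methyl acetate (butenolide) | CC(=O)OCC1=C([C@H](O[Si](CC)(CC)CC)C[C@](C)(O)C2(O)CC[C@](C)(C=C)O2)COC1=O | intermediate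
24 | ozonide of 23 at the vinyl group (1,2,4-trioxolan-3-yl in place of vinyl) | CC(=O)OCC1=C([C@H](O[Si](CC)(CC)CC)C[C@](C)(O)C2(O)CC[C@](C)(C3OOCO3)O2)COC1=O | intermediate
25 | {4-[(1R,3S)-3-[(5R)-5-formyl-2-hydroxy-5-methyloxolan-2-yl]-3-hydroxy-1-(triethylsilyloxy)butyl]-2-oxo-2,5-dihydrofuran-3-yl}methyl acetate | CC(=O)OCC1=C([C@H](O[Si](CC)(CC)CC)C[C@](C)(O)C2(O)CC[C@](C)(C=O)O2)COC1=O | intermediate
26 | (1S,4R,8R,10S)-13-acetoxy-1,4-epoxy-1,5,10-trihydroxy-8-(triethylsilyloxy)germacr-7(11)-en-12,6-olide (C5 and C6 epimers) | CC[Si](CC)(CC)O[C@@H]1C[C@](C)(O)[C@]2(O)CC[C@](C)(C(O)C3OC(=O)C(COC(C)=O)=C31)O2 | intermediate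
27 | 5-O-acetate of 26 | CC[Si](CC)(CC)O[C@@H]1C[C@](C)(O)[C@]2(O)CC[C@](C)(C(OC(C)=O)C3OC(=O)C(COC(C)=O)=C31)O2 | intermediate
28 | (1S,4R,5E,8R,10S)-13-acetoxy-1,4-epoxy-1,10-dihydroxy-8-(triethylsilyloxy)germacra-5,7(11)-dien-12,6-olide | CC[Si](CC)(CC)O[C@@H]1C[C@](C)(O)[C@]2(O)CC[C@](C)(/C=C3/OC(=O)C(COC(C)=O)=C31)O2 | intermediate
29 | (1S,4R,5E,8R,10S)-13-acetoxy-1,4-epoxy-1,8,10-trihydroxygermacra-5,7(11)-dien-12,6-olide | O[C@@H]1C[C@](C)(O)[C@]2(O)CC[C@](C)(/C=C3/OC(=O)C(COC(C)=O)=C31)O2 | intermediate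
30 | (1S,4R,5E,8R,10S)-13-acetoxy-1,4-epoxy-1,10-dihydroxy-8-(2-methylprop-2-enoyloxy)germacra-5,7(11)-dien-12,6-olide | C=C(C)C(=O)O[C@@H]1C[C@](C)(O)[C@]2(O)CC[C@](C)(/C=C3/OC(=O)C(COC(C)=O)=C31)O2 | intermediate
31 | (4R,5E,8R,10S)-13-acetoxy-1,4-epoxy-10-hydroxy-8-(2-methylprop-2-enoyloxy)germacra-1,5,7(11)-trien-12,6-olide, CNP0394509.1 | C=C(C)C(=O)O[C@@H]1C[C@](C)(O)C2=CC[C@](C)(/C=C3/OC(=O)C(COC(C)=O)=C31)O2 | target

**Count and risks**

Total step count: 21. Longest linear sequence: 17 steps (8 → 31, steps 5–21); the linalool branch (steps 1–4) joins at step 11.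

The three steps most likely to fail:

Step 11 (key aldol). The risk is incomplete facial or regiochemical control with this functionalised diketone and enol silane. The fallback gives up catalyst control and uses the fixed C4 centre instead. It sets out from 14 and 7: BF3·OEt2 in CH2Cl2 at −78 °C gives, after aqueous work-up, the (3S,7R)-aldol F1 and its (3R,7R)-epimer F2, which still carry the C4 silyl ether. They are diastereomers, not enantiomers, so they are separated by chromatography. Treating F1 with HF·pyridine in THF removes the silyl group and closes the hemiketal, which brings the material back to the route at 17.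

Step 14 (furan photooxygenation). The risk is that the amine removes the wrong bridgehead proton, putting the lactone carbonyl at C6. The fallback replaces singlet oxygen by C–H borylation and oxidation. It sets out from 19: [Ir(OMe)(cod)]2 with 4,4'-di-tert-butyl-2,2'-bipyridine and B2pin2 in THF at 25 °C borylates the sterically most accessible α-C–H (C12) to give the C12 pinacol boronate F3. NaBO3·4H2O in THF/H2O converts the boronate into the 2-hydroxyfuran, which tautomerises to the conjugated butenolide, so the route is rejoined at 23 without the lactol stage.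

Step 17 (ring closure). The risk is that the ten-membered ring does not form by aldol addition of the polyanion (oligomers, retro-aldol). The fallback closes the same C5=C6 bond by an intramolecular Horner–Wadsworth–Emmons olefination. It sets out from 21: dimethyl phosphite and Et3N in CH2Cl2, then methanesulfonic acid, give the γ-phosphonate butenolide F4. Ozonolysis (O3, CH2Cl2, −78 °C; PPh3) passes through the vinyl ozonide F5 to the phosphonate aldehyde F6. LiCl and DBU in MeCN at 2 mM then form the ylidene butenolide directly, and the route is rejoined at 28.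

Further compounds
F1 | step 11 | {4-[(3S,7R)-3-hydroxy-3,7-dimethyl-4-oxo-7-(triethylsilyloxy)non-8-enoyl]furan-3-yl}methyl acetate | CC(=O)OCc1cocc1C(=O)C[C@](C)(O)C(=O)CC[C@@](C)(O[Si](CC)(CC)CC)C=C
F2 | step 11 | {4-[(3R,7R)-3-hydroxy-3,7-dimethyl-4-oxo-7-(triethylsilyloxy)non-8-enoyl]furan-3-yl}methyl acetate | CC(=O)OCc1cocc1C(=O)C[C@@](C)(O)C(=O)CC[C@@](C)(O[Si](CC)(CC)CC)C=C
F3 | step 14 | {4-[(1R,3S)-3-hydroxy-3-[(5R)-2-hydroxy-5-methyl-5-vinyloxolan-2-yl]-1-(triethylsilyloxy)butyl]-2-(4,4,5,5-tetramethyl-1,3,2-dioxaborolan-2-yl)furan-3-yl}methyl acetate | CC(=O)OCc1c(B2OC(C)(C)C(C)(C)O2)occ1[C@H](O[Si](CC)(CC)CC)C[C@](C)(O)C3(O)CC[C@](C)(C=C)O3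
F4 | step 17 | {5-(dimethoxyphosphoryl)-4-[(1R,3S)-3-hydroxy-3-[(5R)-2-hydroxy-5-methyl-5-vinyloxolan-2-yl]-1-(triethylsilyloxy)butyl]-2-oxo-2,5-dihydrofuran-3-yl}methyl acetate | CC(=O)OCC1=C([C@H](O[Si](CC)(CC)CC)C[C@](C)(O)C2(O)CC[C@](C)(C=C)O2)C(P(=O)(OC)OC)OC1=O
F5 | step 17 | ozonide of F4 at the vinyl group (1,2,4-trioxolan-3-yl in place of vinyl) | CC(=O)OCC1=C([C@H](O[Si](CC)(CC)CC)C[C@](C)(O)C2(O)CC[C@](C)(C3OOCO3)O2)C(P(=O)(OC)OC)OC1=O
F6 | step 17 | {5-(dimethoxyphosphoryl)-4-[(1R,3S)-3-[(5R)-5-formyl-2-hydroxy-5-methyloxolan-2-yl]-3-hydroxy-1-(triethylsilyloxy)butyl]-2-oxo-2,5-dihydrofuran-3-yl}methyl acetate | CC(=O)OCC1=C([C@H](O[Si](CC)(CC)CC)C[C@](C)(O)C2(O)CC[C@](C)(C=O)O2)C(P(=O)(OC)OC)OC1=O
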